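**Retrosynthetic overview**
1. Target 26 ⇒ acetylation, Mitsunobu inversion at C5 and Luche reduction ⇒ 6‑methylidene‑5‑ketone 22 ⇒ α‑methylenation of cycloheptanone 19.
2. C2′ carbinol ⇒ Felkin–Anh addition of side‑chain Grignard 17 (C3′–C7′, stereocentre from Shi epoxidation of 13) to C1 methyl ketone 12.
3. 12 ⇒ hydrogenation of acetylcyclopentene 11 ⇒ ozonolysis/aldol of the allyl and methallyl groups of cycloheptanone 8 (as ketal 9).
4. 8 ⇒ one‑carbon ring expansion of cyclohexanone 6 by 1,2‑shift of the quaternary carbon, which inserts CH2 between C=O and C3a.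
5. 6 ⇒ enantioselective conjugate methallylation/enolate allylation of 1. Ring order: six‑membered ring (from 1) → seven (expansion) → five (aldol).

Assumption: the hand of the IDPi catalyst that gives (S)‑4 is picked by screening both enantiomers. Ring atoms are numbered as in decahydroazulene (C1 side chain, C3a methyl, C5 acetoxy, C6 methylidene, C8a ring‑fusion CH); side‑chain atoms are primed.

**Route**

Step 1
Reactants: 1 2‑methylcyclohex‑2‑en‑1‑one; 2 trimethyl(2‑methylallyl)silane; 3 allyl bromide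
Product: 6 (2S,3S)-2-allyl-2-methyl-3-(2-methylallyl)cyclohexan-1-one, via silyl enol ether 4 (not isolated), via lithium enolate 5 (not isolated)
Conditions: chiral IDPi Brønsted acid (2 mol%), 2 (1.5 equiv), toluene, −60 °C; then THF, MeLi, 0 °C; 3, DMPU, −78 → 0 °C
Reagents that add atoms: none
Why: Proposed new method: a silylium Lewis acid paired with a confined chiral imidodiphosphorimidate anion (formed in situ from the acid and 2) silylates the enone oxygen of 1, the methallylsilane adds at C3 on the face left open by the anion and the β‑silyl cation hands its silyl group back, releasing (S)‑enol silane 4 with the enolate regiochemistry fixed; the closest known reactions are the Lewis‑acid Hosomi–Sakurai conjugate allylation and chiral‑counteranion silylium Mukaiyama–Michael additions, not yet shown for conjugate allylation of an α‑substituted cycloalkenone; MeLi then gives lithium enolate 5, which is allylated anti to the C3 substituent (classical conjugate addition/enolate alkylation, trans) to set the quaternary centre.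

Step 2
Reactants: 6 (2S,3S)-2-allyl-2-methyl-3-(2-methylallyl)cyclohexan-1-one
Product: 8 (3R,4S)-3-allyl-3-methyl-4-(2-methylallyl)cycloheptan-1-one, via dibromomethyl carbinol 7 (not isolated)
Conditions: CH2Br2, LiTMP, THF, −78 °C; then n‑BuLi, −78 → 0 °C; H2O
Reagents that add atoms: dibromomethane BrCBr
Why: β‑Oxido carbenoid ring expansion (Nozaki–Yamamoto type): LiCHBr2 adds to the ketone, Br/Li exchange gives a carbenoid, and α‑elimination drives a 1,2‑shift in which the more substituted quaternary α‑carbon migrates with retention, so CH2 is inserted between the carbonyl and the quaternary centre and no stereocentre is made or lost.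

Step 3
Reactants: 8 (3R,4S)-3-allyl-3-methyl-4-(2-methylallyl)cycloheptan-1-one
Product: 9 (7R,8S)-7-allyl-7-methyl-8-(2-methylallyl)-1,4-dioxaspiro[4.6]undecane
Conditions: (TMSOCH2)2, TMSOTf (5 mol%), CH2Cl2, −78 → −20 °C
Reagents that add atoms: 1,2‑bis(trimethylsilyloxy)ethane C[Si](C)(C)OCCO[Si](C)(C)C
Why: Noyori ketalisation under aprotic conditions masks the only carbonyl so that the later Grignard addition meets a single ketone, and the 1,1‑disubstituted alkene is not isomerised at low temperature.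

Step 4
Reactants: 9 (7R,8S)-7-allyl-7-methyl-8-(2-methylallyl)-1,4-dioxaspiro[4.6]undecane
Product: 11 1-[(3aR,8aR)-5,5-(ethylenedioxy)-3a-methyl-3,3a,4,5,6,7,8,8a-octahydroazulen-1-yl]ethan-1-one, via keto aldehyde 10 (not isolated)
Conditions: O3, CH2Cl2/MeOH, −78 °C; Me2S; then KOH, MeOH, 0 °C → rt
Reagents that add atoms: ozone [O-][O+]=O
Why: Ozonolysis turns allyl into CH2CHO and methallyl into CH2COCH3, and base closes the five‑membered ring by intramolecular aldol condensation of the ketone methylene onto the aldehyde, the conjugated acetylcyclopentene being the thermodynamic sink; the ring‑fusion centres cannot epimerise.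

Step 5
Reactants: 11 1-[(3aR,8aR)-5,5-(ethylenedioxy)-3a-methyl-3,3a,4,5,6,7,8,8a-octahydroazulen-1-yl]ethan-1-one
Product: 12 1-[(1S,3aR,8aS)-5,5-(ethylenedioxy)-3a-methyldecahydroazulen-1-yl]ethan-1-one
Conditions: H2 (1 atm), 10% Pd/C, EtOAc, rt
Reagents that add atoms: none
Why: Heterogeneous hydrogenation adds H2 to the enone C=C from the α‑face, anti to the axial angular methyl (as for Δ16‑20‑oxo steroids), which places the acetyl group β at C1 (1S).

Step 6
Reactants: 13 5‑bromo‑2‑methylpent‑2‑ene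
Product: 14 (S)-3-(2-bromoethyl)-2,2-dimethyloxirane
Conditions: L‑fructose‑derived Shi ketone (30 mol%), Oxone, K2CO3, Bu4NHSO4, MeCN/DMM/aq. buffer, 0 °C
Reagents that add atoms: Oxone (potassium peroxymonosulfate) [K+].[O-]S(=O)(=O)OO
Why: Shi asymmetric epoxidation of a trisubstituted alkene through the spiro dioxirane transition state, the enantiomeric ketone giving the (S)‑epoxide that becomes C5′.

Step 7
Reactants: 14 (S)-3-(2-bromoethyl)-2,2-dimethyloxirane
Product: 15 (S)-5-bromo-2-methylpent-1-en-3-ol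
Conditions: Et2AlCl, LiTMP (gives Et2Al–TMP), benzene, 0 °C; aq. Rochelle salt
Reagents that add atoms: none
Why: Yamamoto aluminium‑amide isomerisation of an epoxide to an allylic alcohol by syn β‑elimination of a methyl proton; the C–O bond at the stereocentre is not broken, so (S) is kept.

Step 8
Reactants: 15 (S)-5-bromo-2-methylpent-1-en-3-ol
Product: 16 (S)-[(5-bromo-2-methylpent-1-en-3-yl)oxy](tert-butyl)dimethylsilane
Conditions: TBSCl, imidazole, DMF, rt
Reagents that add atoms: tert‑butyldimethylsilyl chloride CC(C)(C)[Si](C)(C)Cl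
Why: Standard silylation protects the secondary allylic alcohol for Grignard formation and for the later base and Mitsunobu steps.

Step 9
Reactants: 12 1-[(1S,3aR,8aS)-5,5-(ethylenedioxy)-3a-methyldecahydroazulen-1-yl]ethan-1-one; 16 (S)-[(5-bromo-2-methylpent-1-en-3-yl)oxy](tert-butyl)dimethylsilane
Product: 18 (2S,5S)-5-[(tert-butyldimethylsilyl)oxy]-2-[(1S,3aR,8aS)-5,5-(ethylenedioxy)-3a-methyldecahydroazulen-1-yl]-6-methylhept-6-en-2-ol, via Grignard reagent 17 (not isolated)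
Conditions: 16, Mg, THF, 40 °C; then LaCl3·2LiCl, 12, THF, −20 → 0 °C
Reagents that add atoms: none
Why: Lanthanum‑promoted Grignard 1,2‑addition to the methyl ketone follows the Felkin–Anh model (attack anti to the C1–C8a bond, past H‑1), the same sense as the 20‑oxo‑steroid to (20S)‑carbinol addition, setting C2′ as S; the ketal keeps C5 inert and the low basicity avoids epimerisation at C1.

Step 10
Reactants: 18 (2S,5S)-5-[(tert-butyldimethylsilyl)oxy]-2-[(1S,3aR,8aS)-5,5-(ethylenedioxy)-3a-methyldecahydroazulen-1-yl]-6-methylhept-6-en-2-ol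
Product: 19 (1S,3aR,8aS)-1-[(2S,5S)-5-[(tert-butyldimethylsilyl)oxy]-2-hydroxy-6-methylhept-6-en-2-yl]-3a-methyloctahydroazulen-5(1H)-one
Conditions: PPTS, acetone/H2O, 50 °C
Reagents that add atoms: water O
Why: Mild acetal hydrolysis frees the C5 ketone while the TBS ether and the tertiary alcohol survive PPTS.

Step 11
Reactants: 19 (1S,3aR,8aS)-1-[(2S,5S)-5-[(tert-butyldimethylsilyl)oxy]-2-hydroxy-6-methylhept-6-en-2-yl]-3a-methyloctahydroazulen-5(1H)-one
Product: 22 (1S,3aR,8aS)-1-[(2S,5S)-5-[(tert-butyldimethylsilyl)oxy]-2-hydroxy-6-methylhept-6-en-2-yl]-3a-methyl-6-methylideneoctahydroazulen-5(1H)-one, via Mannich base 20 (not isolated), via methiodide 21 (not isolated)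
Conditions: LDA (2.3 equiv), THF, −78 °C; CH2=NMe2+ I−, −78 → 0 °C; then MeI, CH2Cl2; aq. NaHCO3
Reagents that add atoms: Eschenmoser's salt (N,N‑dimethylmethylideneammonium iodide) C=[N+](C)C.[I-]
Why: Kinetic deprotonation takes the open C6–H and not the neopentyl C4–H beside the quaternary centre, the enolate undergoes a Mannich reaction, and quaternisation/elimination gives the α‑methylene ketone; the extra base only holds the tertiary alcohol as its alkoxide.

Step 12
Reactants: 22 (1S,3aR,8aS)-1-[(2S,5S)-5-[(tert-butyldimethylsilyl)oxy]-2-hydroxy-6-methylhept-6-en-2-yl]-3a-methyl-6-methylideneoctahydroazulen-5(1H)-one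
Product: 23 (2S,5S)-5-[(tert-butyldimethylsilyl)oxy]-2-[(1S,3aR,5R,8aS)-5-hydroxy-3a-methyl-6-methylidenedecahydroazulen-1-yl]-6-methylhept-6-en-2-ol
Conditions: NaBH4, CeCl3·7H2O, MeOH, −78 °C
Reagents that add atoms: none
Why: Luche 1,2‑reduction of the enone; hydride comes from the α‑face, anti to the 1,3‑related axial angular methyl (cf. 2‑ and 11‑oxo steroids), giving the 5β (5R) allylic alcohol.

Step 13
Reactants: 23 (2S,5S)-5-[(tert-butyldimethylsilyl)oxy]-2-[(1S,3aR,5R,8aS)-5-hydroxy-3a-methyl-6-methylidenedecahydroazulen-1-yl]-6-methylhept-6-en-2-ol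
Product: 24 (1S,3aR,5S,8aS)-1-[(2S,5S)-5-[(tert-butyldimethylsilyl)oxy]-2-hydroxy-6-methylhept-6-en-2-yl]-3a-methyl-6-methylidenedecahydroazulen-5-yl acetate
Conditions: AcOH, PPh3, DIAD, toluene, 0 °C → rt
Reagents that add atoms: acetic acid CC(=O)O
Why: Mitsunobu esterification inverts C5 by SN2 attack of acetate on the open α‑face, giving the 5α (5S) acetate; the tertiary alcohol is inert and the other secondary oxygen is silylated.

Step 14
Reactants: 24 (1S,3aR,5S,8aS)-1-[(2S,5S)-5-[(tert-butyldimethylsilyl)oxy]-2-hydroxy-6-methylhept-6-en-2-yl]-3a-methyl-6-methylidenedecahydroazulen-5-yl acetate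
Product: 26 (1S,3aR,5S,8aS)-1-[(2S,5S)-5-acetoxy-2-hydroxy-6-methylhept-6-en-2-yl]-3a-methyl-6-methylidenedecahydroazulen-5-yl acetate, via alcohol 25 (not isolated)
Conditions: HF·pyridine, pyridine/THF, 0 °C → rt; then Ac2O, DMAP (cat.), 0 °C → rt
Reagents that add atoms: acetic anhydride CC(=O)OC(C)=O
Why: Fluoride cleaves the TBS ether and the freed secondary allylic alcohol is acetylated in the same pot, while the tertiary C2′ alcohol is too hindered to acylate and no stereocentre is touched.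

**Compound list**
1 | 2‑methylcyclohex‑2‑en‑1‑one | CC1=CCCCC1=O | starting material
2 | trimethyl(2‑methylallyl)silane | CC(=C)C[Si](C)(C)C | starting material
3 | allyl bromide | C=CCBr | starting material
4 | (S)‑trimethyl{[2‑methyl‑3‑(2‑methylallyl)cyclohex‑1‑en‑1‑yl]oxy}silane (not isolated) | C[Si](C)(C)OC1=C(C)[C@H](CC(C)=C)CCC1 | intermediate
5 | lithium (S)‑2‑methyl‑3‑(2‑methylallyl)cyclohex‑1‑en‑1‑olate (not isolated) | [Li+].[O-]C1=C(C)[C@H](CC(C)=C)CCC1 | intermediate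
6 | (2S,3S)‑2‑allyl‑2‑methyl‑3‑(2‑methylallyl)cyclohexan‑1‑one | C=CC[C@]1(C)C(=O)CCC[C@H]1CC(C)=C | intermediate
7 | (2S,3S)‑2‑allyl‑1‑(dibromomethyl)‑2‑methyl‑3‑(2‑methylallyl)cyclohexan‑1‑ol, C1 not controlled, present as lithium alkoxide (not isolated) | C=CC[C@]1(C)C(O)(C(Br)Br)CCC[C@H]1CC(C)=C | intermediate
8 | (3R,4S)‑3‑allyl‑3‑methyl‑4‑(2‑methylallyl)cycloheptan‑1‑one | C=CC[C@]1(C)CC(=O)CCC[C@H]1CC(C)=C | intermediate
9 | (7R,8S)‑7‑allyl‑7‑methyl‑8‑(2‑methylallyl)‑1,4‑dioxaspiro[4.6]undecane | C=CC[C@]1(C)CC2(OCCO2)CCC[C@H]1CC(C)=C | intermediate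
10 | 2‑[(7R,8S)‑7‑methyl‑8‑(2‑oxopropyl)‑1,4‑dioxaspiro[4.6]undecan‑7‑yl]acetaldehyde (not isolated) | O=CC[C@]1(C)CC2(OCCO2)CCC[C@H]1CC(C)=O | intermediate
11 | 1‑[(3aR,8aR)‑5,5‑(ethylenedioxy)‑3a‑methyl‑3,3a,4,5,6,7,8,8a‑octahydroazulen‑1‑yl]ethan‑1‑one | CC(=O)C1=CC[C@]2(C)CC3(OCCO3)CCC[C@@H]12 | intermediate
12 | 1‑[(1S,3aR,8aS)‑5,5‑(ethylenedioxy)‑3a‑methyldecahydroazulen‑1‑yl]ethan‑1‑one | CC(=O)[C@H]1CC[C@]2(C)CC3(OCCO3)CCC[C@@H]12 | intermediate
13 | 5‑bromo‑2‑methylpent‑2‑ene | CC(C)=CCCBr | starting material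
14 | (S)‑3‑(2‑bromoethyl)‑2,2‑dimethyloxirane | BrCC[C@@H]1OC1(C)C | intermediate
15 | (S)‑5‑bromo‑2‑methylpent‑1‑en‑3‑ol | C=C(C)[C@H](CCBr)O | intermediate
16 | (S)‑[(5‑bromo‑2‑methylpent‑1‑en‑3‑yl)oxy](tert‑butyl)dimethylsilane | C=C(C)[C@H](CCBr)O[Si](C)(C)C(C)(C)C | intermediate
17 | {(3S)‑3‑[(tert‑butyldimethylsilyl)oxy]‑4‑methylpent‑4‑en‑1‑yl}magnesium bromide (not isolated) | C=C(C)[C@H](CC[Mg]Br)O[Si](C)(C)C(C)(C)C | intermediate
18 | (2S,5S)‑5‑[(tert‑butyldimethylsilyl)oxy]‑2‑[(1S,3aR,8aS)‑5,5‑(ethylenedioxy)‑3a‑methyldecahydroazulen‑1‑yl]‑6‑methylhept‑6‑en‑2‑ol | C=C(C)[C@H](CC[C@](C)(O)[C@H]1CC[C@]2(C)CC3(OCCO3)CCC[C@@H]12)O[Si](C)(C)C(C)(C)C | intermediate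
19 | (1S,3aR,8aS)‑1‑[(2S,5S)‑5‑[(tert‑butyldimethylsilyl)oxy]‑2‑hydroxy‑6‑methylhept‑6‑en‑2‑yl]‑3a‑methyloctahydroazulen‑5(1H)‑one | C=C(C)[C@H](CC[C@](C)(O)[C@H]1CC[C@]2(C)CC(=O)CCC[C@@H]12)O[Si](C)(C)C(C)(C)C | intermediate
20 | 6‑[(dimethylamino)methyl] derivative of 19, C6 epimers (not isolated) | C=C(C)[C@H](CC[C@](C)(O)[C@H]1CC[C@]2(C)CC(=O)C(CN(C)C)CC[C@@H]12)O[Si](C)(C)C(C)(C)C | intermediate
21 | 6‑[(trimethylammonio)methyl] derivative of 19, iodide (not isolated) | C=C(C)[C@H](CC[C@](C)(O)[C@H]1CC[C@]2(C)CC(=O)C(C[N+](C)(C)C)CC[C@@H]12)O[Si](C)(C)C(C)(C)C.[I-] | intermediate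
22 | (1S,3aR,8aS)‑1‑[(2S,5S)‑5‑[(tert‑butyldimethylsilyl)oxy]‑2‑hydroxy‑6‑methylhept‑6‑en‑2‑yl]‑3a‑methyl‑6‑methylideneoctahydroazulen‑5(1H)‑one | C=C(C)[C@H](CC[C@](C)(O)[C@H]1CC[C@]2(C)CC(=O)C(=C)CC[C@@H]12)O[Si](C)(C)C(C)(C)C | intermediate
23 | (2S,5S)‑5‑[(tert‑butyldimethylsilyl)oxy]‑2‑[(1S,3aR,5R,8aS)‑5‑hydroxy‑3a‑methyl‑6‑methylidenedecahydroazulen‑1‑yl]‑6‑methylhept‑6‑en‑2‑ol | C=C(C)[C@H](CC[C@](C)(O)[C@H]1CC[C@]2(C)C[C@@H](O)C(=C)CC[C@@H]12)O[Si](C)(C)C(C)(C)C | intermediate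
24 | (1S,3aR,5S,8aS)‑1‑[(2S,5S)‑5‑[(tert‑butyldimethylsilyl)oxy]‑2‑hydroxy‑6‑methylhept‑6‑en‑2‑yl]‑3a‑methyl‑6‑methylidenedecahydroazulen‑5‑yl acetate | C=C(C)[C@H](CC[C@](C)(O)[C@H]1CC[C@]2(C)C[C@H](OC(C)=O)C(=C)CC[C@@H]12)O[Si](C)(C)C(C)(C)C | intermediate
25 | (1S,3aR,5S,8aS)‑1‑[(2S,5S)‑2,5‑dihydroxy‑6‑methylhept‑6‑en‑2‑yl]‑3a‑methyl‑6‑methylidenedecahydroazulen‑5‑yl acetate (not isolated) | C=C(C)[C@H](CC[C@](C)(O)[C@H]1CC[C@]2(C)C[C@H](OC(C)=O)C(=C)CC[C@@H]12)O | intermediate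
26 | (1S,3aR,5S,8aS)‑1‑[(2S,5S)‑5‑acetoxy‑2‑hydroxy‑6‑methylhept‑6‑en‑2‑yl]‑3a‑methyl‑6‑methylidenedecahydroazulen‑5‑yl acetate (CNP0151143.1) | C=C(C)[C@H](CC[C@](C)(O)[C@H]1CC[C@]2(C)C[C@H](OC(C)=O)C(=C)CC[C@@H]12)OC(C)=O | target

**Step count**
Total: 14 steps. Longest linear sequence: 11 steps (1–5, then 9–14, from 1); the side‑chain arm is 3 steps (6–8).

**Three steps most likely to fail**

Step 1 (proposed new method; risks are low enantioselectivity or 1,2‑attack). The fallback is a racemic synthesis by known chemistry followed by resolution, and it sets out from 1 and 2. TiCl4‑mediated Hosomi–Sakurai addition (CH2Cl2, −78 °C) gives racemic 2‑methyl‑3‑(2‑methylallyl)cyclohexan‑1‑one F1. Thermodynamic silylation (TMSCl, NaI, Et3N, MeCN) gives the more substituted enol silane as the racemate, that is 4 together with the (R)‑enol silane F2. MeLi and then allyl bromide, as in step 1, give through 5 and the enantiomeric lithium enolate F3 the racemic trans ketone, that is 6 together with the (2R,3R)‑ketone F4. Preparative chiral SFC removes F4 and the route is rejoined at 6.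

Step 2 (risk: the CH2 carbon migrates instead of the quaternary carbon, or the hindered ketone is enolised). The fallback fixes the regiochemistry by construction with a known Ito–Saegusa ring expansion, and it sets out from 4, taken from step 1 before MeLi is added and isolated by distillation. Furukawa cyclopropanation (Et2Zn, CH2I2, CH2Cl2, 0 °C) gives the siloxycyclopropane F5. FeCl3 in DMF at 0 °C cleaves the internal cyclopropane bond to the ring‑expanded β‑chloro ketone F6, and NaOAc in MeOH eliminates HCl to give (S)‑3‑methyl‑4‑(2‑methylallyl)cyclohept‑2‑en‑1‑one F7. Copper‑catalysed conjugate addition of allylmagnesium bromide with TMSCl, anti to the C4 substituent, gives the enol silane F8, which is hydrolysed on acidic work‑up. The route is rejoined at 8.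

Step 13 (risk: SN2′ delivery of acetate to the exocyclic CH2, elimination to a diene, or no reaction at the hindered allylic alcohol). The fallback replaces substrate‑controlled reduction plus inversion by a reagent‑controlled reduction, and it sets out from 22. (R)‑Me‑CBS with catecholborane (toluene, −78 °C) reduces the enone directly to the (5S)‑allylic alcohol F9, and Ac2O/pyridine/DMAP acetylates it. The route is rejoined at 24.

**Further compounds**
F1 | step 1 | 2‑methyl‑3‑(2‑methylallyl)cyclohexan‑1‑one (racemic, C2 epimer mixture) | CC1C(=O)CCCC1CC(C)=C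
F2 | step 1 | (R)‑trimethyl{[2‑methyl‑3‑(2‑methylallyl)cyclohex‑1‑en‑1‑yl]oxy}silane | C[Si](C)(C)OC1=C(C)[C@@H](CC(C)=C)CCC1
F3 | step 1 | lithium (R)‑2‑methyl‑3‑(2‑methylallyl)cyclohex‑1‑en‑1‑olate | [Li+].[O-]C1=C(C)[C@@H](CC(C)=C)CCC1
F4 | step 1 | (2R,3R)‑2‑allyl‑2‑methyl‑3‑(2‑methylallyl)cyclohexan‑1‑one | C=CC[C@@]1(C)C(=O)CCC[C@@H]1CC(C)=C
F5 | step 2 | trimethyl{[(5S)‑6‑methyl‑5‑(2‑methylallyl)bicyclo[4.1.0]heptan‑1‑yl]oxy}silane | C[Si](C)(C)OC12CCC[C@@H](CC(C)=C)C1(C)C2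
F6 | step 2 | (4S)‑3‑chloro‑3‑methyl‑4‑(2‑methylallyl)cycloheptan‑1‑one | CC1(Cl)CC(=O)CCC[C@H]1CC(C)=C
F7 | step 2 | (S)‑3‑methyl‑4‑(2‑methylallyl)cyclohept‑2‑en‑1‑one | CC1=CC(=O)CCC[C@H]1CC(C)=C
F8 | step 2 | {[(3S,4S)‑3‑allyl‑3‑methyl‑4‑(2‑methylallyl)cyclohept‑1‑en‑1‑yl]oxy}trimethylsilane | C=CC[C@]1(C)C=C(O[Si](C)(C)C)CCC[C@H]1CC(C)=C
F9 | step 13 | (2S,5S)‑5‑[(tert‑butyldimethylsilyl)oxy]‑2‑[(1S,3aR,5S,8aS)‑5‑hydroxy‑3a‑methyl‑6‑methylidenedecahydroazulen‑1‑yl]‑6‑methylhept‑6‑en‑2‑ol | C=C(C)[C@H](CC[C@](C)(O)[C@H]1CC[C@]2(C)C[C@H](O)C(=C)CC[C@@H]12)O[Si](C)(C)C(C)(C)C
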